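Everything rests on cutting the bond between the bridge CH2 and C1 of ring A, the 3,5-dimethoxy-4-prenylphenyl ring. A nickel-electrocatalytic decarboxylative arylation forges this C(sp3)–C(sp2) bond in one operation and delivers the ArCH2–CH2Ar' bridge already saturated, so the prenyl C=C of ring A never meets a hydrogenation catalyst. The feature exploited is that ring B plus bridge is a masked dihydrocinnamate: O1, C8–OH, C7–OH and the C4a–C4–C3 chain of daphnetin become C2–OMe, C3–OH, C4–OAc and the two bridge carbons. The coupling partners are the N-acyloxyphthalimide of 3-[2-methoxy-3,4-bis(methoxymethoxy)phenyl]propanoic acid and 5-bromo-1,3-dimethoxy-2-prenylbenzene.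

Key step: step 8

Remark on the chemistry: the target has no stereocentre and its only C=C carries two identical methyl groups. It is therefore achiral, and "single enantiomer" sets no stereochemical task.

Step 1
Reactants: 1 daphnetin (7,8-dihydroxy-2H-chromen-2-one)
Product: 2 7,8-bis(methoxymethoxy)-2H-chromen-2-one
Conditions: MOMCl (3 equiv), i-Pr2NEt (4 equiv), DMF, 0 °C → rt, Ar
Reagents that add atoms: chloromethyl methyl ether, COCCl
Why: Williamson-type O-alkylation with an excess of the very reactive chloromethyl ether caps both the acidic 7-OH and the more crowded 8-OH as MOM acetals that tolerate base and hydrogenation, while the hindered amine leaves the lactone alone.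

Step 2
Reactants: 2 7,8-bis(methoxymethoxy)-2H-chromen-2-one
Product: 3 7,8-bis(methoxymethoxy)chroman-2-one
Conditions: H2 (3 atm), 10% Pd/C, EtOAc, rt
Reagents that add atoms: none
Why: Heterogeneous catalytic hydrogenation saturates the conjugated C3=C4 bond of the coumarin while MOM acetals, lactone and arene stay inert in an aprotic solvent, and the step is placed here because no prenyl group is present yet.

Step 3
Reactants: 3 7,8-bis(methoxymethoxy)chroman-2-one
Product: 6 3-[2-methoxy-3,4-bis(methoxymethoxy)phenyl]propanoic acid, via disodium 3-[3,4-bis(methoxymethoxy)-2-oxidophenyl]propanoate 4 (not isolated), via sodium 3-[2-methoxy-3,4-bis(methoxymethoxy)phenyl]propanoate 5 (not isolated)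
Conditions: 2 M aq NaOH, THF, rt, Ar; Me2SO4, 0 °C → rt; aq NaOH, 50 °C; then 1 M HCl to pH 4, 0 °C, immediate extraction
Reagents that add atoms: sodium hydroxide, [Na+].[OH-]; dimethyl sulfate, COS(=O)(=O)OC
Why: Hydroxide saponifies the aryl-ester lactone irreversibly and frees the former O1 as a phenoxide, which undergoes Williamson O-methylation in the same pot (the classical aqueous NaOH/dimethyl sulfate phenol methylation), the warm hydroxide stage cleaves any methyl ester formed on the side, and unmethylated material merely relactonises to neutral 3 on acidification and is removed by extraction.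

Step 4
Reactants: 6 3-[2-methoxy-3,4-bis(methoxymethoxy)phenyl]propanoic acid
Product: 7 1,3-dioxoisoindolin-2-yl 3-[2-methoxy-3,4-bis(methoxymethoxy)phenyl]propanoate
Conditions: N-hydroxyphthalimide (1.1 equiv), DIC (1.1 equiv), DMAP (10 mol %), CH2Cl2, rt
Reagents that add atoms: N-hydroxyphthalimide, O=C1c2ccccc2C(=O)N1O
Why: Steglich-type carbodiimide esterification of an unhindered primary acid with the acidic N-hydroxyimide is fast at room temperature and neutral enough for the MOM acetals.

Step 5
Reactants: 8 1,3-dimethoxybenzene; 9 prenyl bromide (1-bromo-3-methylbut-2-ene)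
Product: 11 1,3-dimethoxy-2-(3-methylbut-2-en-1-yl)benzene, via (2,6-dimethoxyphenyl)lithium 10 (not isolated)
Conditions: n-BuLi (1.05 equiv), THF, 0 °C → rt; CuBr·SMe2 (10 mol %), then 9, −40 °C → rt
Reagents that add atoms: none
Why: Directed ortho-metalation removes the C2 proton that both methoxy groups acidify and chelate, and the copper-catalysed allylic substitution then occurs at the open CH2 terminus of 9 (SN2, not SN2') because the other allylic terminus is fully substituted and the nucleophile is di-ortho-substituted.

Step 6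
Reactants: 11 1,3-dimethoxy-2-(3-methylbut-2-en-1-yl)benzene
Product: 12 2-[3,5-dimethoxy-4-(3-methylbut-2-en-1-yl)phenyl]-4,4,5,5-tetramethyl-1,3,2-dioxaborolane
Conditions: [Ir(OMe)(cod)]2 (1.5 mol %), dtbpy (3 mol %), B2pin2 (1.0 equiv), THF, 60 °C, stopped at full conversion; silica plug
Reagents that add atoms: bis(pinacolato)diboron, CC1(C)OB(OC1(C)C)B1OC(C)(C)C(C)(C)O1
Why: Iridium-catalysed aromatic C–H borylation is sterically governed and therefore selects C5–H, the only ring hydrogen without an ortho substituent, while the trisubstituted prenyl alkene is a poor substrate for borylation or hydroboration with this catalyst at moderate temperature.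

Step 7
Reactants: 12 2-[3,5-dimethoxy-4-(3-methylbut-2-en-1-yl)phenyl]-4,4,5,5-tetramethyl-1,3,2-dioxaborolane
Product: 13 5-bromo-1,3-dimethoxy-2-(3-methylbut-2-en-1-yl)benzene
Conditions: CuBr2 (3 equiv), MeOH/H2O (1:1), 80 °C, followed closely and stopped at conversion
Reagents that add atoms: copper(II) bromide, [Cu+2].[Br-].[Br-]
Why: Copper(II)-mediated bromodeboronation runs through boron-to-copper transmetalation, oxidation to aryl-copper(III) by a second CuBr2 and C–Br reductive elimination, so bromine lands ipso at C5 and not at the methoxy-activated C4/C6 positions, and the half-aqueous medium keeps the copper salt solvated, which should keep bromine transfer to the alkene slow.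

Step 8
Reactants: 7 1,3-dioxoisoindolin-2-yl 3-[2-methoxy-3,4-bis(methoxymethoxy)phenyl]propanoate; 13 5-bromo-1,3-dimethoxy-2-(3-methylbut-2-en-1-yl)benzene
Product: 14 1-{2-[3,5-dimethoxy-4-(3-methylbut-2-en-1-yl)phenyl]ethyl}-2-methoxy-3,4-bis(methoxymethoxy)benzene
Conditions: 7 (1.5 equiv), 13 (1 equiv), NiCl2·6H2O (20 mol %), 2,2'-bipyridine (20 mol %), AgNO3 (0.3 equiv, coats the cathode), NMP, undivided cell, Mg(+)/RVC(−), constant current, ca. 3 F/mol, rt
Reagents that add atoms: none
Why: Cathodic reduction supplies low-valent (bpy)Ni, which adds oxidatively into the C5–Br bond of 13, while single-electron reduction of the phthalimide unit of 7 breaks the N–O bond and expels CO2 and phthalimide anion to leave the primary 2-arylethyl radical. The aryl-nickel(II) species traps this radical, and reductive elimination from nickel(III) forms the bond between the bridge CH2 and C1 of ring A, the magnesium anode paying for both electrons. The closest known reaction type is the nickel-electrocatalytic decarboxylative arylation of N-hydroxyphthalimide esters with aryl halides, a cross-electrophile coupling established for primary alkyl esters. No ring is closed and no stereocentre is created. The selectivity needed is cross-coupling over biaryl formation, radical dimerisation, reduction to the ethylarene and β-hydride loss to the styrene; it is secured by the two free positions ortho to bromine (the methoxy groups sit meta and are mildly activating), by current-limited release of an unhindered primary radical and by the excess of 7. The trisubstituted prenyl alkene is a poor acceptor for a nucleophilic alkyl radical, a 1,2-aryl shift of the radical would be degenerate, and MOM acetals and aryl methyl ethers are inert in this neutral reductive medium.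

Step 9
Reactants: 14 1-{2-[3,5-dimethoxy-4-(3-methylbut-2-en-1-yl)phenyl]ethyl}-2-methoxy-3,4-bis(methoxymethoxy)benzene
Product: 15 4-{2-[3,5-dimethoxy-4-(3-methylbut-2-en-1-yl)phenyl]ethyl}-3-methoxybenzene-1,2-diol
Conditions: p-TsOH·H2O (0.3 equiv), MeOH, 40 °C, Ar; product used directly
Reagents that add atoms: none
Why: Acid-catalysed transacetalisation to methanol strips both aryl MOM groups as volatile dimethoxymethane at an acidity too low to protonate the trisubstituted alkene, which in addition has only methyl ethers as ring neighbours and so cannot close a chroman.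

Step 10
Reactants: 15 4-{2-[3,5-dimethoxy-4-(3-methylbut-2-en-1-yl)phenyl]ethyl}-3-methoxybenzene-1,2-diol
Product: 16 4-{2-[3,5-dimethoxy-4-(3-methylbut-2-en-1-yl)phenyl]ethyl}-2-hydroxy-3-methoxyphenyl acetate (target CNP0143232.0)
Conditions: Ac2O (1.0 equiv, slow addition), pyridine (3 equiv), CH2Cl2, −20 → 0 °C, Ar
Reagents that add atoms: acetic anhydride, CC(=O)OC(C)=O
Why: Kinetically controlled pyridine-mediated O-acylation with one equivalent of anhydride should pick the ring-B 4-OH, which has a free ortho position and gains nucleophilicity by donating its hydrogen bond to O3, over the 3-OH, which is wedged between C2–OMe and C4–O and tied to the methoxy oxygen, and any acyl migration between the neighbouring oxygens should drain toward the same less crowded ester of the less acidic phenol.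

Compound list
1 | daphnetin (7,8-dihydroxy-2H-chromen-2-one) | O=C1C=Cc2ccc(O)c(O)c2O1 | starting material
2 | 7,8-bis(methoxymethoxy)-2H-chromen-2-one | O=C1C=Cc2ccc(OCOC)c(OCOC)c2O1 | intermediate
3 | 7,8-bis(methoxymethoxy)chroman-2-one | O=C1CCc2ccc(OCOC)c(OCOC)c2O1 | intermediate
4 | disodium 3-[3,4-bis(methoxymethoxy)-2-oxidophenyl]propanoate | [Na+].[Na+].[O-]C(=O)CCc1ccc(OCOC)c(OCOC)c1[O-] | intermediate
5 | sodium 3-[2-methoxy-3,4-bis(methoxymethoxy)phenyl]propanoate | [Na+].[O-]C(=O)CCc1ccc(OCOC)c(OCOC)c1OC | intermediate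
6 | 3-[2-methoxy-3,4-bis(methoxymethoxy)phenyl]propanoic acid | OC(=O)CCc1ccc(OCOC)c(OCOC)c1OC | intermediate
7 | 1,3-dioxoisoindolin-2-yl 3-[2-methoxy-3,4-bis(methoxymethoxy)phenyl]propanoate | O=C(CCc1ccc(OCOC)c(OCOC)c1OC)ON1C(=O)c2ccccc2C1=O | intermediate
8 | 1,3-dimethoxybenzene | COc1cccc(OC)c1 | starting material
9 | prenyl bromide (1-bromo-3-methylbut-2-ene) | CC(C)=CCBr | starting material
10 | (2,6-dimethoxyphenyl)lithium | [Li]c1c(OC)cccc1OC | intermediate
11 | 1,3-dimethoxy-2-(3-methylbut-2-en-1-yl)benzene | COc1cccc(OC)c1CC=C(C)C | intermediate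
12 | 2-[3,5-dimethoxy-4-(3-methylbut-2-en-1-yl)phenyl]-4,4,5,5-tetramethyl-1,3,2-dioxaborolane | COc1cc(B2OC(C)(C)C(C)(C)O2)cc(OC)c1CC=C(C)C | intermediate
13 | 5-bromo-1,3-dimethoxy-2-(3-methylbut-2-en-1-yl)benzene | COc1cc(Br)cc(OC)c1CC=C(C)C | intermediate
14 | 1-{2-[3,5-dimethoxy-4-(3-methylbut-2-en-1-yl)phenyl]ethyl}-2-methoxy-3,4-bis(methoxymethoxy)benzene | COc1cc(CCc2ccc(OCOC)c(OCOC)c2OC)cc(OC)c1CC=C(C)C | intermediate
15 | 4-{2-[3,5-dimethoxy-4-(3-methylbut-2-en-1-yl)phenyl]ethyl}-3-methoxybenzene-1,2-diol | COc1cc(CCc2ccc(O)c(O)c2OC)cc(OC)c1CC=C(C)C | intermediate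
16 | 4-{2-[3,5-dimethoxy-4-(3-methylbut-2-en-1-yl)phenyl]ethyl}-2-hydroxy-3-methoxyphenyl acetate | COc1cc(CCc2ccc(OC(C)=O)c(O)c2OC)cc(OC)c1CC=C(C)C | target

Total step count: 10. Longest linear sequence: 7 (steps 1–4 and 8–10). The ring-A arm contributes steps 5–7.

Steps most likely to fail

Step 7 (and, to a lesser degree, step 6). Bromine transfer from CuBr2 to the electron-rich prenyl alkene may compete with ipso-bromination. The alkene may also be hydroborated or shifted into conjugation during the borylation. The fallback brings the alkene in only after the copper step.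
- It sets out from 8. Lithiation to 10 as in step 5 and a quench with iodine would give 2-iodo-1,3-dimethoxybenzene F1.
- The same iridium borylation at C5 would give 2-(4-iodo-3,5-dimethoxyphenyl)-4,4,5,5-tetramethyl-1,3,2-dioxaborolane F2.
- CuBr2 in aqueous methanol would then give 5-bromo-2-iodo-1,3-dimethoxybenzene F3.
- Chemoselective iodine–magnesium exchange (i-PrMgCl·LiCl, THF, −20 °C) would give (4-bromo-2,6-dimethoxyphenyl)magnesium chloride F4. C–I exchanges far faster than C–Br, and the two ortho methoxy groups stabilise the carbanion.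
- Copper-catalysed allylation of this Grignard reagent with 9 comes back to the route at 13.

Step 8. Several processes may erode the cross-coupling: premature reduction of the ester to the ethylarene, radical dimerisation, β-hydride loss from the alkyl-nickel species, or sluggish oxidative addition of the electronically neutral bromide. The fallback makes the same bond by a redox-neutral polar route instead of cross-electrophile electrolysis.
- It sets out from 13. Bromine–lithium exchange (n-BuLi, THF, −78 °C) would give [3,5-dimethoxy-4-(3-methylbut-2-en-1-yl)phenyl]lithium F5.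
- ZnCl2 would convert it into [3,5-dimethoxy-4-(3-methylbut-2-en-1-yl)phenyl]zinc chloride F6.
- Nickel-catalysed decarboxylative Negishi-type arylation of 7 (NiCl2·glyme, dtbbpy, THF/DMF, rt) comes back at 14.

Step 10. Acylation may spread over both phenols, run on to double acetylation, or be blurred by acyl migration between the neighbouring oxygens. The fallback tells the two oxygens apart at the outset, where the lactone makes them electronically different.
- It sets out from 1. One equivalent each of SEMCl and i-Pr2NEt (DMF, −10 °C) should alkylate only the 7-OH, which is both the vinylogous-acid phenol and the less crowded one. This gives 8-hydroxy-7-{[2-(trimethylsilyl)ethoxy]methoxy}-2H-chromen-2-one F7.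
- MOMCl/i-Pr2NEt would cap the 8-OH to give 8-(methoxymethoxy)-7-{[2-(trimethylsilyl)ethoxy]methoxy}-2H-chromen-2-one F8.
- The operations of steps 2–4 would lead through the chroman-2-one F9, the ring-opened disodium salt F10, the sodium carboxylate F11 and the propanoic acid F12 to the phthalimide ester F13.
- The electrolysis of step 8 with 13 would give the 4-O-SEM 3-O-MOM bibenzyl F14.
- TBAF (THF/DMPU, 60 °C) would remove only the SEM group to give the 4-hydroxy 3-O-MOM bibenzyl F15, and Ac2O/pyridine/DMAP would give the 4-O-acetyl 3-O-MOM bibenzyl F16.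
- Silica-supported NaHSO4 in CH2Cl2 at rt, a non-nucleophilic medium in which aryl acetates persist, would cleave the last MOM group and come back at 16.

Further compounds
F1 | step 7 | 2-iodo-1,3-dimethoxybenzene | COc1cccc(OC)c1I
F2 | step 7 | 2-(4-iodo-3,5-dimethoxyphenyl)-4,4,5,5-tetramethyl-1,3,2-dioxaborolane | COc1cc(B2OC(C)(C)C(C)(C)O2)cc(OC)c1I
F3 | step 7 | 5-bromo-2-iodo-1,3-dimethoxybenzene | COc1cc(Br)cc(OC)c1I
F4 | step 7 | (4-bromo-2,6-dimethoxyphenyl)magnesium chloride | COc1cc(Br)cc(OC)c1[Mg]Cl
F5 | step 8 | [3,5-dimethoxy-4-(3-methylbut-2-en-1-yl)phenyl]lithium | [Li]c1cc(OC)c(CC=C(C)C)c(OC)c1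
F6 | step 8 | [3,5-dimethoxy-4-(3-methylbut-2-en-1-yl)phenyl]zinc chloride | Cl[Zn]c1cc(OC)c(CC=C(C)C)c(OC)c1
F7 | step 10 | 8-hydroxy-7-{[2-(trimethylsilyl)ethoxy]methoxy}-2H-chromen-2-one | O=C1C=Cc2ccc(OCOCC[Si](C)(C)C)c(O)c2O1
F8 | step 10 | 8-(methoxymethoxy)-7-{[2-(trimethylsilyl)ethoxy]methoxy}-2H-chromen-2-one | O=C1C=Cc2ccc(OCOCC[Si](C)(C)C)c(OCOC)c2O1
F9 | step 10 | 8-(methoxymethoxy)-7-{[2-(trimethylsilyl)ethoxy]methoxy}chroman-2-one | O=C1CCc2ccc(OCOCC[Si](C)(C)C)c(OCOC)c2O1
F10 | step 10 | disodium 3-[3-(methoxymethoxy)-2-oxido-4-{[2-(trimethylsilyl)ethoxy]methoxy}phenyl]propanoate | [Na+].[Na+].[O-]C(=O)CCc1ccc(OCOCC[Si](C)(C)C)c(OCOC)c1[O-]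
F11 | step 10 | sodium 3-[2-methoxy-3-(methoxymethoxy)-4-{[2-(trimethylsilyl)ethoxy]methoxy}phenyl]propanoate | [Na+].[O-]C(=O)CCc1ccc(OCOCC[Si](C)(C)C)c(OCOC)c1OC
F12 | step 10 | 3-[2-methoxy-3-(methoxymethoxy)-4-{[2-(trimethylsilyl)ethoxy]methoxy}phenyl]propanoic acid | OC(=O)CCc1ccc(OCOCC[Si](C)(C)C)c(OCOC)c1OC
F13 | step 10 | 1,3-dioxoisoindolin-2-yl 3-[2-methoxy-3-(methoxymethoxy)-4-{[2-(trimethylsilyl)ethoxy]methoxy}phenyl]propanoate | O=C(CCc1ccc(OCOCC[Si](C)(C)C)c(OCOC)c1OC)ON1C(=O)c2ccccc2C1=O
F14 | step 10 | 4-O-SEM 3-O-MOM bibenzyl | COc1cc(CCc2ccc(OCOCC[Si](C)(C)C)c(OCOC)c2OC)cc(OC)c1CC=C(C)C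
F15 | step 10 | 4-{2-[3,5-dimethoxy-4-(3-methylbut-2-en-1-yl)phenyl]ethyl}-3-methoxy-2-(methoxymethoxy)phenol | COc1cc(CCc2ccc(O)c(OCOC)c2OC)cc(OC)c1CC=C(C)C
F16 | step 10 | 4-{2-[3,5-dimethoxy-4-(3-methylbut-2-en-1-yl)phenyl]ethyl}-3-methoxy-2-(methoxymethoxy)phenyl acetate | COc1cc(CCc2ccc(OC(C)=O)c(OCOC)c2OC)cc(OC)c1CC=C(C)C
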